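All constants were set for the occasion; no experiment stands behind them.

Take as unit the half-life of the charge, and count how many of them each run holds.

| setting | north | north-east | south | east |
|---|---|---|---|---|
| substrate | 0.076 M | 0.076 M | 0.076 M | 0.076 M |
| enzyme | 5.0 µM | 8.0 µM | 12 µM | 15 µM |
| time | 2.5 h | 2.5 h | 2.5 h | 2.5 h |

    substrate + enzyme → target + enzyme, rate k1*[substrate]*[enzyme]/(1 + ([substrate]/Km1) + ([substrate]/Ksi1)^2) (Km1 = 31 mM, Ksi1 = 27 mM, k1 = 4.0 × 10⁵ /M/h)
    substrate → uncatalysed product (k2 = 0.034 /h)
    enzyme + enzyme ⇌ resting dimer (K3 = 46000 /M, k3 = 82000 /M/h)

* amount of target at the end, in percent of the substrate charged for north, north-east, south, east, in this order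
* how that number moves from the first to the last of them (falls all the way / hardly changes / falls, then rises / rises all the way / rises, then falls)

- a step written with two of one species runs at k times the square of its concentration and takes two of it each time
- "hardly changes" means that all values lie within two and a half points (for a concentration: within two and a half percent of the largest)
- run time (north): 2.5 h

Set the enzyme first. Resting dimer falls apart with a half-life of 0.389 h, shorter than the run, so take the dimer step as at equilibrium. Counting two enzyme in each dimer, this gives c(enzyme) = 3.72 µM in north and 8.44 µM in east.

Now divide the rate law by c(substrate) and integrate. The lifetimes needed, each being the pseudo-first-order lifetime at low substrate, one over k times c(enzyme), are the logarithm of the fall, plus the fall over Km, plus the fall of the square over twice Ksi squared. The first halving costs 4.89 lifetimes, the next 2.05, the next 1.19.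

So define the inhibited half-life of the charge, the first halving's cost divided by k times free enzyme: in north it is 3.28 h. Set the uncatalysed step aside, because its half-life of 20 h is longer.

North's run is shorter than its half-life, so expect target below 50.0 %. East holds 8.44 lifetimes against 8.13 for 3 halvings, so expect about 87.5 % target. Free enzyme is higher in east, so the row should rise.

The forecast gives 39.6 %, 60.4 %, 82.5 %, 91 %, rises all the way, holding that “target climbs steadily with enzyme”. Its east value stands above this reckoning.

The flasks give 39.4 %, 60.2 %, 82.5 %, 91.2 %, rises all the way.

In north, with a reckoned half-life of 3.28 h, the catalysed and the uncatalysed step ran side by side up to 2.50 h and together left 54.1 % substrate; the uncatalysed step made 6.55 % of the charge, and enzyme stood at 74.5 % free and 25.5 % as resting dimer. In east the same quantity reckons 1.45 h; that flask holds 48.2 % substrate at 1.25 h, and at 2.50 h it holds 4.65 %.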